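**Retrosynthetic overview**
1. Chondrillin 15 ⇐ acid-catalysed methanol exchange on the cyclic peroxyhemiketal 14. The only ring (the 1,2-dioxine) closes last, by addition of the C3 hydroperoxide to the C6 ketone of a Z-enone.
2. (3R)-γ-Hydroperoxy enone 12 ⇐ racemate 11 (enantiomer separation) ⇐ C3–O bond from triplet O2 by radical-chain oxygenation of the skipped enone 10.
3. 10 ⇐ cross-metathesis (C3=C4) of allyl ketone 8 with methyl but-3-enoate 9.
4. 8 ⇐ hexadecylzirconocene + CO + allyl bromide; the C16 chain ⇐ two heptyl Grignard units + (E)-1,2-dichloroethene, then chain-walking hydrozirconation.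

Assumption: the SMILES is read as (3R,6S), with hexadecyl and CH2CO2Me cis on the ring; chain positions are numbered C1 (ester carbon) to C22, so C3 and C6 are also ring positions 3 and 6.

C3 is not induced: the radical step gives the racemate and C3 is fixed by resolution in step 5. C6 is set in the final ketalisation under equilibrating conditions, and the 6S ketal is isolated by chromatography. Step 1 uses two molecules of 1 for each molecule of 2.

**Step 1**
Reactants: 1 1-bromoheptane; 2 (E)-1,2-dichloroethene
Product: 4 (E)-hexadec-8-ene, via heptylmagnesium bromide 3 (not isolated)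
Conditions: 1 (2.3 equiv in total), Mg, THF, 40 °C; then 2 (1.0 equiv), NiCl2(dppp) (1 mol%), THF/Et2O, 0 °C to reflux
Reagents that add atoms: 1-bromoheptane (the second equivalent of 1, likewise used as Grignard reagent 3) CCCCCCCBr
Why: A twofold Kumada–Corriu cross-coupling of two molecules of the primary alkyl Grignard reagent with the two C–Cl bonds of the alkenyl dichloride joins two C7 units through the C2 linker, and the alkene geometry is irrelevant because the double bond is walked to the chain end in step 2.

**Step 2**
Reactants: 4 (E)-hexadec-8-ene; 5 allyl bromide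
Product: 8 icos-1-en-4-one, via hexadecylzirconocene chloride 6 (not isolated), via heptadecanoylzirconocene chloride 7 (not isolated)
Conditions: Cp2Zr(H)Cl (1.5 equiv), THF, 45 °C; CO (1 atm), rt; then 5 (1.5 equiv), CuI (10 mol%), THF/DMF, 0 °C to rt; neutral work-up
Reagents that add atoms: carbon monoxide [C-]#[O+]
Why: Hydrozirconation with chain walking (reversible β-hydride elimination and re-insertion) places Zr on the terminal carbon, CO insertion gives the acylzirconocene as an acyl anion equivalent, and copper-catalysed allylation delivers the β,γ-unsaturated ketone under neutral conditions that do not move the double bond into conjugation.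

**Step 3**
Reactants: 8 icos-1-en-4-one; 9 methyl but-3-enoate
Product: 10 methyl (3E)-6-oxodocos-3-enoate
Conditions: 9 (4 equiv), (H2IMes)(PCy3)Cl2Ru=CHPh (second-generation Grubbs catalyst, 3 mol%), 1,4-benzoquinone (10 mol%), CH2Cl2, 40 °C, Ar
Reagents that add atoms: none
Why: Olefin cross-metathesis of two terminal alkenes is driven by loss of ethene and builds the C3=C4 bond (E/Z about 4:1, both usable because the geometry is erased in step 4), with benzoquinone suppressing Ru–H mediated migration of the double bond.

**Step 4 (key step)**
Reactants: 10 methyl (3E)-6-oxodocos-3-enoate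
Product: 11 methyl (4E)-3-hydroperoxy-6-oxodocos-4-enoate (racemic)
Conditions: O2 (1 atm), N-hydroxyphthalimide (10 mol%), di-tert-butyl hyponitrite (2 mol%), PhCF3/MeCN (3:1), 30 °C, dark, stopped near 70% conversion
Reagents that add atoms: dioxygen O=O
Why: Radical-chain autoxidation of a β,γ-unsaturated ketone (the behaviour known for cholest-5-en-3-one and β-isophorone): phthalimide-N-oxyl and peroxyl chain carriers abstract the weak keto-allylic C5–H, triplet O2 adds to the γ terminus (C3) of the 1-acylallyl radical to form the C3–O bond and the conjugated enone, any C5 peroxyl isomer converges by allylic peroxyl (Schenck) rearrangement, and H transfer from N-hydroxyphthalimide releases the hydroperoxide, which is racemic at C3 because the radical is planar.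

**Step 5**
Reactants: 11 methyl (4E)-3-hydroperoxy-6-oxodocos-4-enoate (racemic)
Product: 12 methyl (3R,4E)-3-hydroperoxy-6-oxodocos-4-enoate
Conditions: preparative HPLC on amylose tris(3,5-dimethylphenylcarbamate), hexane/i-PrOH, 10 °C
Reagents that add atoms: none
Why: Enantiomer separation on a polysaccharide chiral stationary phase, routine for allylic hydroperoxide methyl esters, fixes C3 as R (assignment checked on an aliquot by PPh3 reduction and Mosher ester analysis), and the 3S enantiomer can in principle be racemised for recycling by re-exposure to the step 4 conditions through reversible loss of O2 from its peroxyl radical.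

**Step 6**
Reactants: 12 methyl (3R,4E)-3-hydroperoxy-6-oxodocos-4-enoate
Product: 15 chondrillin (methyl 2-[(3R,6S)-6-hexadecyl-6-methoxy-3,6-dihydro-1,2-dioxin-3-yl]acetate), via Z-hydroperoxy enone 13 (not isolated), via peroxyhemiketal 14 (not isolated)
Conditions: hv (350 nm), CH2Cl2, 0 °C; then TsOH·H2O (5 mol%), MeOH, rt; silica gel chromatography, with the 6R ketal fraction returned to TsOH/MeOH
Reagents that add atoms: methanol CO
Why: Photochemical E to Z isomerisation of the enone gives 13, which is drained by spontaneous addition of the hydroperoxide to the ketone (peroxyhemiketalisation to 14), and acid-catalysed exchange with methanol through the allylic peroxycarbenium ion sets C6 under equilibrating conditions as a roughly 1:1, silica-separable pair of ketal epimers, from which the 6S ketal 15 is isolated while the 6R fraction re-equilibrates through the same cation on resubmission and C3 stays untouched.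

**Compound list**
1 | 1-bromoheptane | CCCCCCCBr | starting material
2 | (E)-1,2-dichloroethene | Cl/C=C/Cl | starting material
3 | heptylmagnesium bromide | CCCCCCC[Mg]Br | intermediate
4 | (E)-hexadec-8-ene | CCCCCCC/C=C/CCCCCCC | intermediate
5 | allyl bromide (3-bromoprop-1-ene) | C=CCBr | starting material
6 | hexadecylzirconocene chloride (chloro(hexadecyl)bis(cyclopentadienyl)zirconium) | CCCCCCCCCCCCCCCC[Zr](Cl)(C1C=CC=C1)C1C=CC=C1 | intermediate
7 | heptadecanoylzirconocene chloride | CCCCCCCCCCCCCCCCC(=O)[Zr](Cl)(C1C=CC=C1)C1C=CC=C1 | intermediate
8 | icos-1-en-4-one | C=CCC(=O)CCCCCCCCCCCCCCCC | intermediate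
9 | methyl but-3-enoate | COC(=O)CC=C | starting material
10 | methyl (3E)-6-oxodocos-3-enoate (used as E/Z mixture) | CCCCCCCCCCCCCCCCC(=O)C/C=C/CC(=O)OC | intermediate
11 | methyl (4E)-3-hydroperoxy-6-oxodocos-4-enoate (racemic) | CCCCCCCCCCCCCCCCC(=O)/C=C/C(OO)CC(=O)OC | intermediate
12 | methyl (3R,4E)-3-hydroperoxy-6-oxodocos-4-enoate | CCCCCCCCCCCCCCCCC(=O)/C=C/[C@H](OO)CC(=O)OC | intermediate
13 | methyl (3R,4Z)-3-hydroperoxy-6-oxodocos-4-enoate | CCCCCCCCCCCCCCCCC(=O)/C=C\[C@H](OO)CC(=O)OC | intermediate
14 | methyl 2-[(3R)-6-hexadecyl-6-hydroxy-3,6-dihydro-1,2-dioxin-3-yl]acetate (both C6 epimers) | CCCCCCCCCCCCCCCCC1(O)C=C[C@@H](CC(=O)OC)OO1 | intermediate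
15 | chondrillin, methyl 2-[(3R,6S)-6-hexadecyl-6-methoxy-3,6-dihydro-1,2-dioxin-3-yl]acetate | CCCCCCCCCCCCCCCC[C@@]1(OC)C=C[C@@H](CC(=O)OC)OO1 | target

**Total step count:** 6 (five bond-forming steps and one resolution). **Longest linear sequence:** 6.

**Steps most likely to fail, with fallbacks**

Step 4 (radical oxygenation). The risks are competition from the ester-allylic C2–H, which would lead to the 4-hydroperoxy-2-enoate, and over-oxidation at C3. The fallback sets out from 10 and comes back at 11. It is a Schenck ene reaction with singlet oxygen (O2, meso-tetraphenylporphyrin, visible light, CH2Cl2, 0 °C), a pericyclic C–O bond formation that takes H from the more activated C5 and moves the double bond into conjugation with the ketone. The regioisomer from attack at C4 is removed by chromatography. It makes no new compound (none F0).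

Step 3 (cross-metathesis). The risk is double-bond migration in two allyl carbonyl partners. The fallback sets out from 7 (generated from 4 as in step 2) and comes back at 10. The acylzirconocene is cross-coupled with vinyl bromide (PdCl2(PPh3)2, 5 mol%, THF) to give nonadec-1-en-3-one F1. Cross-metathesis of this enone with methyl pent-4-enoate (second-generation Grubbs catalyst, CH2Cl2, 40 °C) gives methyl (4E)-6-oxodocos-4-enoate F2, a more reliable enone/terminal-alkene pairing. Photodeconjugation (hv 300 nm, hexane, catalytic 1,2-dimethylimidazole) proceeds through the photodienol and its kinetic α-protonation, moves the double bond to C3=C4 and returns 10.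

Step 6 (photoisomerisation with a free hydroperoxide). The risks are O–O cleavage and photoenolisation at C3. The fallback sets out from 12 and comes back at 13. The hydroperoxide is masked with 2-methoxypropene (PPTS, CH2Cl2, 0 °C) as methyl (3R,4E)-3-[(2-methoxypropan-2-yl)peroxy]-6-oxodocos-4-enoate F3. Triplet-sensitised isomerisation (xanthone, 365 nm, benzene) enriches methyl (3R,4Z)-3-[(2-methoxypropan-2-yl)peroxy]-6-oxodocos-4-enoate F4. TsOH in MeOH then cleaves the perketal and releases 13, which closes to 14 and is ketalised to 15 in the same pot.

**Further compounds**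
F1 | step 3 | nonadec-1-en-3-one | C=CC(=O)CCCCCCCCCCCCCCCC
F2 | step 3 | methyl (4E)-6-oxodocos-4-enoate | CCCCCCCCCCCCCCCCC(=O)/C=C/CCC(=O)OC
F0 | step 4 | none | none
F3 | step 6 | methyl (3R,4E)-3-[(2-methoxypropan-2-yl)peroxy]-6-oxodocos-4-enoate | CCCCCCCCCCCCCCCCC(=O)/C=C/[C@H](OOC(C)(C)OC)CC(=O)OC
F4 | step 6 | methyl (3R,4Z)-3-[(2-methoxypropan-2-yl)peroxy]-6-oxodocos-4-enoate | CCCCCCCCCCCCCCCCC(=O)/C=C\[C@H](OOC(C)(C)OC)CC(=O)OC
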